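The route rests on disconnecting C4a–C5, the bond that joins ring A to the pyranone ring C. Ring A (C4a, C5, C6, C7, C8, C8a) carries oxygen at C5, C7 and C8a in the 1,3,5-pattern of a β-polycarbonyl chain, so it is unmasked from a 2,2-dimethyl-1,3-dioxin-4-one: heating releases an acylketene whose ketene carbon (C5) closes on pyranone C3 (future C4a), creating ring A with 5-OH, the C6 side chain and 7-OH fixed in one operation. The precursor is a 5-aryl-4-pyranone bearing at C2 a CH2 link to a 5-alkyl dioxinone, with all three remaining hydroxyls as benzyl ethers.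

Key step: step 9

Remark on the chemistry: the target is taken as the tertiary alcohol drawn (the hydrate of luteone); the tertiary hydroxyl is carried as a benzyl ether, not a silyl ether, so that one neutral hydrogenolysis frees all three hydroxyls and neither fluoride nor acid meets the chain-plus-phenol pair that would close a chroman; the methoxyacrylate is drawn E, but its geometry is lost on pyranone closure.

Step 1
Reactants: 1 2-methylbut-3-en-2-ol
Product: 2 benzyl 2-methylbut-3-en-2-yl ether
Conditions: NaH, BnBr, Bu4NI (cat.), THF/DMF, 0 °C → rt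
Reagents that add atoms: benzyl bromide, BrCc1ccccc1
Why: Williamson etherification of the tertiary sodium alkoxide with benzyl bromide under iodide catalysis should give an ether that survives base, heat and mild acid and is later removed by hydrogenolysis together with the aryl benzyl ethers.

Step 2
Reactants: 3 2,2,6-trimethyl-4H-1,3-dioxin-4-one
Product: 4 5-iodo-2,2,6-trimethyl-4H-1,3-dioxin-4-one
Conditions: NIS, AcOH, rt, dark
Reagents that add atoms: N-iodosuccinimide, O=C1CCC(=O)N1I
Why: C5 is the nucleophilic α-carbon of the vinylogous carbonate, so electrophilic iodination with N-iodosuccinimide in acetic acid should occur there alone.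

Step 3
Reactants: 2 benzyl 2-methylbut-3-en-2-yl ether; 4 5-iodo-2,2,6-trimethyl-4H-1,3-dioxin-4-one
Product: 6 5-[3-(benzyloxy)-3-methylbutyl]-2,2,6-trimethyl-4H-1,3-dioxin-4-one, via B-alkyl-9-BBN borane 5 (not isolated)
Conditions: 9-BBN, THF, rt; then 4, PdCl2(dppf) (5 mol%), AsPh3, Cs2CO3, DMF/THF/H2O, rt
Reagents that add atoms: none
Why: anti-Markovnikov hydroboration puts boron on the terminal carbon, and a B-alkyl Suzuki–Miyaura coupling with the α-iodo-enone-type vinyl iodide at room temperature should form the C5–CH2 bond without opening the dioxinone.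

Step 4
Reactants: 6 5-[3-(benzyloxy)-3-methylbutyl]-2,2,6-trimethyl-4H-1,3-dioxin-4-one
Product: 7 5-[3-(benzyloxy)-3-methylbutyl]-2,2-dimethyl-6-(2-oxopropyl)-4H-1,3-dioxin-4-one
Conditions: LiN(SiMe3)2 (1.1 equiv), THF, −78 °C; AcCl (0.5 equiv), −78 → −20 °C; aq. NH4Cl (unreacted 6 recovered)
Reagents that add atoms: acetyl chloride, CC(=O)Cl
Why: deprotonation of the 6-methyl group gives the vinylogous dienolate, which is C-acylated at the γ-carbon by acetyl chloride (vinylogous Claisen-type acylation); the substituted C5 blocks α-attack, and the more acidic product is deprotonated by the excess dienolate, which prevents a second acylation.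

Step 5
Reactants: 8 2,4-dihydroxyphenylacetic acid
Product: 9 benzyl 2-[2,4-bis(benzyloxy)phenyl]acetate
Conditions: BnBr (3.3 equiv), K2CO3, DMF, 60 °C
Reagents that add atoms: benzyl bromide, BrCc1ccccc1
Why: exhaustive O-benzylation (Williamson etherification of both phenols and SN2 esterification of the carboxylate) should give one fully protected compound in a single operation.

Step 6
Reactants: 9 benzyl 2-[2,4-bis(benzyloxy)phenyl]acetate
Product: 11 benzyl (2E)-2-[2,4-bis(benzyloxy)phenyl]-3-methoxyprop-2-enoate, via formyl ester sodium enolate 10 (not isolated)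
Conditions: NaH, HCO2Bn, THF, 0 °C → rt; then Me2SO4, DMF, rt
Reagents that add atoms: benzyl formate, O=COCc1ccccc1; dimethyl sulfate, COS(=O)(=O)OC
Why: crossed Claisen condensation with the non-enolisable formate (benzyl formate matches the benzyl ester, so alkoxide exchange is degenerate) gives the stabilised formyl-ester enolate, which dimethyl sulfate alkylates on oxygen to the β-methoxyacrylate, the standard preparation of 2-aryl-3-methoxyacrylates.

Step 7
Reactants: 11 benzyl (2E)-2-[2,4-bis(benzyloxy)phenyl]-3-methoxyprop-2-enoate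
Product: 12 (2E)-2-[2,4-bis(benzyloxy)phenyl]-3-methoxyprop-2-enoic acid
Conditions: LiOH, THF/MeOH/H2O, 40 °C; then 1 M HCl to pH 3, 0 °C
Reagents that add atoms: lithium hydroxide, [Li+].[OH-]
Why: saponification of the ester should leave the base-stable enol ether and the benzyl ethers untouched, and brief cold acidification gives the free acid, which has no α-hydrogen.

Step 8
Reactants: 12 (2E)-2-[2,4-bis(benzyloxy)phenyl]-3-methoxyprop-2-enoic acid; 7 5-[3-(benzyloxy)-3-methylbutyl]-2,2-dimethyl-6-(2-oxopropyl)-4H-1,3-dioxin-4-one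
Product: 15 5-[2,4-bis(benzyloxy)phenyl]-2-({5-[3-(benzyloxy)-3-methylbutyl]-2,2-dimethyl-4-oxo-4H-1,3-dioxin-6-yl}methyl)-4H-pyran-4-one, via acyl imidazolide 13 (not isolated), via triketone enol ether 14 (not isolated)
Conditions: 12, CDI, THF, rt; 7 (2 equiv), LiN(iPr)2 (4.2 equiv), THF, −78 °C, then the imidazolide solution, −78 → −40 °C; AcOH; crude, PPTS (cat.), PhMe, 40 °C
Reagents that add atoms: none
Why: the dianion of the keto-dioxinone (first proton from the doubly activated CH2, second from the terminal methyl) is acylated at its terminal carbon by the non-enolisable imidazolide (crossed Claisen condensation of a 1,3-dicarbonyl dianion), and under mild acid the enol oxygen of the ketone next to the dioxinone CH2 adds to the β-methoxy enone and expels methanol (6-endo-trig oxa-Michael addition–elimination) to close the 4-pyranone.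

Step 9
Reactants: 15 5-[2,4-bis(benzyloxy)phenyl]-2-({5-[3-(benzyloxy)-3-methylbutyl]-2,2-dimethyl-4-oxo-4H-1,3-dioxin-6-yl}methyl)-4H-pyran-4-one
Product: 17 3-[2,4-bis(benzyloxy)phenyl]-6-[3-(benzyloxy)-3-methylbutyl]-5,7-dihydroxy-4H-chromen-4-one, via acylketene 16 (not isolated)
Conditions: PhMe (0.005 M), 110 °C, slow addition of 15 to the refluxing solvent, N2 sweep, 4 Å molecular sieves
Reagents that add atoms: none
Why: Thermal retro-(4+2) fragmentation of the 2,2-dimethyl-1,3-dioxin-4-one expels acetone and unveils acylketene 16, in which the former dioxinone carbonyl carbon is the ketene carbon (future C5). Enolisation of the C7 ketone toward C8 gives a (Z)-dienylketene whose termini, C5 and the enol-ether-like pyranone C3 (future C4a), join by 6π electrocyclisation (equivalently an intramolecular C-acylation of the pyranone), and the resulting cyclohexadienone tautomerises to the 5-hydroxy aromatic ring, which is hydrogen-bonded to the C4 carbonyl. The closest known reaction types are the thermolysis of dioxinones to acylketenes used in biomimetic polyketide aromatisations and the 6π closure of dienylketenes to phenols that ends the Danheiser benzannulation, including closures onto (hetero)aromatic C=C bonds. Ring A closes in the six-membered electrocyclic mode between C4a and C5, and no stereocentre is created. The step needs regioselectivity and chemoselectivity: the chain order makes C4a the only carbon the ketene can reach (attack from C8 would give a four-membered ring), so hydroxyl, alkyl and hydroxyl must fall at C5, C6 and C7. Compound 15 holds no free hydroxyl (the benzylated tertiary alcohol cannot form a δ-lactone), the C6 alkyl group slows ketene dimerisation, and dry, neutral, highly dilute conditions with removal of acetone suppress hydrolysis and avoid base-induced opening of the pyranone.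

Step 10
Reactants: 17 3-[2,4-bis(benzyloxy)phenyl]-6-[3-(benzyloxy)-3-methylbutyl]-5,7-dihydroxy-4H-chromen-4-one
Product: 18 luteone hydride, 3-(2,4-dihydroxyphenyl)-5,7-dihydroxy-6-(3-hydroxy-3-methylbutyl)-4H-chromen-4-one
Conditions: H2 (1 atm), 10% Pd/C, EtOAc/MeOH, rt, stopped after uptake of three equivalents
Reagents that add atoms: none
Why: hydrogenolysis of the two aryl benzyl ethers and the tertiary alkyl benzyl ether under neutral conditions should free all three hydroxyls without acid, so the side chain cannot cyclise onto a phenol, and stopping at three equivalents of hydrogen spares the C2=C3 bond.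

Compound list
1 | 2-methylbut-3-en-2-ol | CC(C)(O)C=C | starting material
2 | benzyl 2-methylbut-3-en-2-yl ether | C=CC(C)(C)OCc1ccccc1 | intermediate
3 | 2,2,6-trimethyl-4H-1,3-dioxin-4-one | CC1=CC(=O)OC(C)(C)O1 | starting material
4 | 5-iodo-2,2,6-trimethyl-4H-1,3-dioxin-4-one | CC1=C(I)C(=O)OC(C)(C)O1 | intermediate
5 | 9-[3-(benzyloxy)-3-methylbutyl]-9-borabicyclo[3.3.1]nonane (not isolated) | CC(C)(CCB1C2CCCC1CCC2)OCc1ccccc1 | intermediate
6 | 5-[3-(benzyloxy)-3-methylbutyl]-2,2,6-trimethyl-4H-1,3-dioxin-4-one | CC1=C(CCC(C)(C)OCc2ccccc2)C(=O)OC(C)(C)O1 | intermediate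
7 | 5-[3-(benzyloxy)-3-methylbutyl]-2,2-dimethyl-6-(2-oxopropyl)-4H-1,3-dioxin-4-one | CC(=O)CC1=C(CCC(C)(C)OCc2ccccc2)C(=O)OC(C)(C)O1 | intermediate
8 | 2,4-dihydroxyphenylacetic acid | OC(=O)Cc1ccc(O)cc1O | starting material
9 | benzyl 2-[2,4-bis(benzyloxy)phenyl]acetate | O=C(Cc1ccc(OCc2ccccc2)cc1OCc1ccccc1)OCc1ccccc1 | intermediate
10 | benzyl 2-[2,4-bis(benzyloxy)phenyl]-3-oxopropanoate, present as its sodium enolate (not isolated) | O=CC(C(=O)OCc1ccccc1)c1ccc(OCc2ccccc2)cc1OCc1ccccc1 | intermediate
11 | benzyl (2E)-2-[2,4-bis(benzyloxy)phenyl]-3-methoxyprop-2-enoate | CO/C=C(/C(=O)OCc1ccccc1)c1ccc(OCc2ccccc2)cc1OCc1ccccc1 | intermediate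
12 | (2E)-2-[2,4-bis(benzyloxy)phenyl]-3-methoxyprop-2-enoic acid | CO/C=C(/C(=O)O)c1ccc(OCc2ccccc2)cc1OCc1ccccc1 | intermediate
13 | (2E)-2-[2,4-bis(benzyloxy)phenyl]-1-(1H-imidazol-1-yl)-3-methoxyprop-2-en-1-one (not isolated) | CO/C=C(/C(=O)n1ccnc1)c1ccc(OCc2ccccc2)cc1OCc1ccccc1 | intermediate
14 | 6-{(5E)-5-[2,4-bis(benzyloxy)phenyl]-6-methoxy-2,4-dioxohex-5-en-1-yl}-5-[3-(benzyloxy)-3-methylbutyl]-2,2-dimethyl-4H-1,3-dioxin-4-one (not isolated) | CO/C=C(/C(=O)CC(=O)CC1=C(CCC(C)(C)OCc2ccccc2)C(=O)OC(C)(C)O1)c1ccc(OCc2ccccc2)cc1OCc1ccccc1 | intermediate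
15 | 5-[2,4-bis(benzyloxy)phenyl]-2-({5-[3-(benzyloxy)-3-methylbutyl]-2,2-dimethyl-4-oxo-4H-1,3-dioxin-6-yl}methyl)-4H-pyran-4-one | CC(C)(CCC1=C(Cc2cc(=O)c(-c3ccc(OCc4ccccc4)cc3OCc3ccccc3)co2)OC(C)(C)OC1=O)OCc1ccccc1 | intermediate
16 | acylketene 2-{[5-(2,4-bis(benzyloxy)phenyl)-4-oxo-4H-pyran-2-yl]acetyl}-5-(benzyloxy)-5-methylhex-1-en-1-one (not isolated) | O=C=C(CCC(C)(C)OCc1ccccc1)C(=O)Cc1cc(=O)c(-c2ccc(OCc3ccccc3)cc2OCc2ccccc2)co1 | intermediate
17 | 3-[2,4-bis(benzyloxy)phenyl]-6-[3-(benzyloxy)-3-methylbutyl]-5,7-dihydroxy-4H-chromen-4-one | CC(C)(CCc1c(O)cc2occ(-c3ccc(OCc4ccccc4)cc3OCc3ccccc3)c(=O)c2c1O)OCc1ccccc1 | intermediate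
18 | luteone hydride, 3-(2,4-dihydroxyphenyl)-5,7-dihydroxy-6-(3-hydroxy-3-methylbutyl)-4H-chromen-4-one | CC(C)(O)CCc1c(O)cc2occ(-c3ccc(O)cc3O)c(=O)c2c1O | target

Total step count: 10. Longest linear sequence: 6 steps (steps 1, 3, 4, 8, 9, 10; the branches through step 2 and through steps 5–7 are equally long).

Steps most likely to fail

1. Step 9. Enolisation toward C8 and ring closure may be slower than bimolecular consumption of the acylketene (dimerisation, capture by traces of water or by the phenol of product already formed), so that material is lost before C4a–C5 forms. The fallback sets out from 15 and separates ketene release from ring closure. Heating 15 in toluene with excess methanol at 110 °C should trap acylketene 16 as the racemic methyl β-keto ester, methyl 2-{[5-(2,4-bis(benzyloxy)phenyl)-4-oxo-4H-pyran-2-yl]acetyl}-5-(benzyloxy)-5-methylhexanoate F1. Treatment with the non-nucleophilic base LiN(SiMe3)2 (3 equiv, THF, −78 °C → rt) should then give the dianion, whose pyranone-centred carbon attacks the ester in a Dieckmann-type Claisen condensation, the classical base-mediated closure of polyketo esters to acylphloroglucinol rings. Loss of methoxide and tautomerisation bring the route back at 17.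

2. Step 8. The dianion may attack the β-carbon of the methoxyacryloyl unit (addition–elimination) or be acylated on oxygen instead of adding to the acyl carbon. The fallback sets out from 11 and 7 and replaces the acylation by an aldol addition and an oxidation. Reduction of 11 with iBu2AlH (CH2Cl2, −78 °C) should give (2E)-2-[2,4-bis(benzyloxy)phenyl]-3-methoxyprop-2-en-1-ol F2, and MnO2 should oxidise it to (2E)-2-[2,4-bis(benzyloxy)phenyl]-3-methoxyprop-2-enal F3. β-Alkoxy enals take hard lithium nucleophiles at the aldehyde carbon, so the dianion of 7 (LiN(iPr)2, THF, −78 °C) should give the racemic aldol 6-{(5E)-5-[2,4-bis(benzyloxy)phenyl]-4-hydroxy-6-methoxy-2-oxohex-5-en-1-yl}-5-[3-(benzyloxy)-3-methylbutyl]-2,2-dimethyl-4H-1,3-dioxin-4-one F4. Buffered Dess–Martin oxidation of F4 returns to the route at 14, which is closed to 15 as in step 8.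

3. Step 3. Transmetalation of the alkylborane may be slow, leaving room for protodeboronation, β-hydride elimination or hydrolytic opening of the dioxinone by the aqueous base. The fallback sets out from 2 and 4 and uses a base-free organozinc coupling. Hydroboration of 2 with 9-BBN (through 5) and oxidation (NaOH, H2O2) should give 3-(benzyloxy)-3-methylbutan-1-ol F5. Iodination (I2, PPh3, imidazole) should give {[(4-iodo-2-methylbutan-2-yl)oxy]methyl}benzene F6, and zinc insertion (Zn dust, LiCl, THF, 40 °C) should give [3-(benzyloxy)-3-methylbutyl]zinc iodide F7. Negishi coupling of F7 with 4 (Pd(OAc)2, SPhos, THF, rt) comes back to the route at 6.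

Further compounds
F1 | step 9 | methyl 2-{[5-(2,4-bis(benzyloxy)phenyl)-4-oxo-4H-pyran-2-yl]acetyl}-5-(benzyloxy)-5-methylhexanoate (racemic) | COC(=O)C(CCC(C)(C)OCc1ccccc1)C(=O)Cc1cc(=O)c(-c2ccc(OCc3ccccc3)cc2OCc2ccccc2)co1
F2 | step 8 | (2E)-2-[2,4-bis(benzyloxy)phenyl]-3-methoxyprop-2-en-1-ol | CO/C=C(/CO)c1ccc(OCc2ccccc2)cc1OCc1ccccc1
F3 | step 8 | (2E)-2-[2,4-bis(benzyloxy)phenyl]-3-methoxyprop-2-enal | CO/C=C(/C=O)c1ccc(OCc2ccccc2)cc1OCc1ccccc1
F4 | step 8 | 6-{(5E)-5-[2,4-bis(benzyloxy)phenyl]-4-hydroxy-6-methoxy-2-oxohex-5-en-1-yl}-5-[3-(benzyloxy)-3-methylbutyl]-2,2-dimethyl-4H-1,3-dioxin-4-one (racemic) | CO/C=C(/C(O)CC(=O)CC1=C(CCC(C)(C)OCc2ccccc2)C(=O)OC(C)(C)O1)c1ccc(OCc2ccccc2)cc1OCc1ccccc1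
F5 | step 3 | 3-(benzyloxy)-3-methylbutan-1-ol | CC(C)(CCO)OCc1ccccc1
F6 | step 3 | {[(4-iodo-2-methylbutan-2-yl)oxy]methyl}benzene | CC(C)(CCI)OCc1ccccc1
F7 | step 3 | [3-(benzyloxy)-3-methylbutyl]zinc iodide | CC(C)(CC[Zn]I)OCc1ccccc1
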